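The readings come from a simulation with made-up constants; scatter was added.

Autumn made target at 9.72 mM/h between 3.00 h and 8.00 h, while summer, under the same gas, made it faster, at 21.5 mM/h. You have these runs, and you want teal and grey:

| setting | autumn | summer | teal | grey |
|---|---|---|---|---|
| starting material | 0.13 M | 0.40 M | 0.20 M | 0.20 M |
| second substrate | 0.50 equiv | 0.50 equiv | 1.00 equiv | 0.500 equiv |
| gas | 27 mM (held) | 27 mM (held) | 27 mM (held) | 27 mM (held) |
| remark | run made earlier | run made earlier |  |  |
| time |  |  | 40 h | 40 h |

| run | time / h | target / % |
|---|---|---|
| autumn | 0.667 | 5.9 |
| autumn | 1.33 | 12.2 |
| autumn | 3.00 | 34.0 |
| autumn | 8.00 | 71.4 |
| summer | 0.667 | 3.2 |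
| summer | 1.33 | 5.1 |
| summer | 3.00 | 15.1 |
| summer | 8.00 | 42.0 |

(standard deviation of a reading: 1 percentage point)

- which of the two there is more of at the end, teal (cross product / target)
- which of the two there is more of at the end, grey (cross product / target)
- amount of target at the end, in percent of the starting material charged, teal
- amount of target at the end, in percent of the starting material charged, grey

- amounts and yields of target count idle adduct too
- at the start none of coupling partner is dissolved
- the analysis behind the earlier runs scatters by 1 percentage point, standard deviation
- what may be going on: starting material + coupling partner -> target; starting material + second substrate -> cross product; gas <-> coupling partner; second substrate + target <-> idle adduct; second substrate + coupling partner -> second product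

That looks contradictory. At 3.00 h autumn had 85.8 mM of its charge not read as target, and summer's pace over those hours would deliver 108 mM, which is more. Yet autumn stood at 71.4% at 8.00 h. Taking autumn as close to its end, I read the missing part as cross product, formed from one starting material and one second substrate. Autumn's part of charged second substrate ending as cross product is then 0.572.

Summer's last reading, 42.0%, is still rising, so its share can't be read. A share can't pass 1, so I set that ceiling at 0.40 M, which may overstate it. Interpolating to 0.20 M gives the cross share, the part of charged second substrate ending as cross product (a selectivity) 0.683.

Both exits of second substrate are proportional to [second substrate], so that concentration cancels from the split, and I use one share for both flasks. Target is the charge minus share times equivalents: 65.9% in grey and 31.7% in teal, where cross product leads.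

The forecast said 70% for teal and 85% for grey, with target ahead in teal and target in grey, holding that the “final split is then set by cross-product loss”. My teal differs from it in both amount and winner.

Teal gives 34.9% of target, and the larger of the two there is cross product. Grey gives 65.6% of target, and the larger of the two there is target.

    starting material + coupling partner → target (k = 0.00940 /M/s)
    starting material + second substrate → cross product (k = 0.00140 /M/s)
    gas ⇌ coupling partner, rate k3*(csat - [coupling partner]) (kL = 3.00 × 10⁻⁴ /s)
    second substrate + target ⇌ idle adduct, settled at all times (K = 62.0 /M)
    second substrate + coupling partner → second product (k = 0.0170 /M/s)

The cross share read from these ends is 0.689 in grey and 0.651 in teal, beside the 0.683 carried. Take the neighbouring flask, grey with 0.300 equiv of second substrate. The same share gives 79.5% of target. That flask ends at 79.3% of target, with cross product at 20.7%.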